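**Plan**

- The diene is cut at the single bond between the ring-A vinyl group and the C(CH3)=CH unit (Suzuki–Miyaura coupling of vinyl iodide 18 with alkenyl boronate 29). This gives a ring-A fragment and a ring-B fragment.
- Ring A is cut at the bond between its CH(CH3) carbon and the neighbouring quaternary C(CH3)2 carbon. The C(CH3)2 carbon is the tertiary radical that an isopropenyl group gives on hydrogen-atom transfer, and the CH(CH3) carbon is the β-carbon of a vinyl sulfone (CH=CH–SO2Ph, later CH–CH3), so the cyclohexane closes 6-exo. The ring methylidene carbon is kept as a carbinol inside a temporary acetonide.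
- Ring B comes from the (S)-Hajos–Parrish ketone. Baeyer–Villiger oxidation turns a ring-fusion C–C bond into the tertiary C–O bond, a silicon tether delivers CH2 to the quaternary carbon with tandem allyl transfer, and a temporary eight-membered lactone fixes the Z geometry of the enal.
- Forward order: ring A (steps 1–12), ring B (steps 13–21), union and unmasking (steps 22–25).
- Stereochemistry: the ring-A CH centre comes from an Evans syn-aldol and relays to CH(CH3) in the ring closure. The ring-B carbinol comes from the Hajos–Parrish ketone, and its two neighbours from the tether and from allylation anti to the angular methyl. The diene geometry comes from Takai olefination, boron–Wittig olefination and stereoretentive coupling.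

Key step: step 6

Remark: organoboron and organometallic species are drawn as monomers, 26 is carried as the mixture of epimers at its phosphonate-bearing carbon, and 25 is drawn as the open hydroxy ketone although it may rest as a six-membered hemiketal.

**Ring A**

Step 1
Reactants: 1 (4S)-4-benzyl-1,3-oxazolidin-2-one; 2 3-methylbut-2-enoyl chloride
Product: 4 (4S)-4-benzyl-3-(3-methylbut-2-enoyl)-1,3-oxazolidin-2-one, via N-lithio oxazolidinone 3 (not isolated)
Conditions: n-BuLi, THF, −78 °C; then 2, −78 → 0 °C
Reagents that add atoms: none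
Why: N-acylation of the lithiated oxazolidinone by the acid chloride at low temperature is the standard imide synthesis and avoids deconjugation of the senecioyl unit; no stereocentre is formed.

Step 2
Reactants: 5 pent-4-enal; 6 phenyl vinyl sulfone
Product: 7 (4E)-5-(phenylsulfonyl)pent-4-enal
Conditions: second-generation Hoveyda–Grubbs catalyst RuCl2(H2IMes)(=CH–C6H4-2-OiPr) (5 mol%), CH2Cl2, 40 °C
Reagents that add atoms: none
Why: Olefin cross-metathesis between a terminal alkene and phenyl vinyl sulfone, which does not homodimerize, is selective for the cross product and gives the E-alkene.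

Step 3
Reactants: 4 (4S)-4-benzyl-3-(3-methylbut-2-enoyl)-1,3-oxazolidin-2-one; 7 (4E)-5-(phenylsulfonyl)pent-4-enal
Product: 9 (4S)-4-benzyl-3-[(2S,3R,6E)-3-hydroxy-7-(phenylsulfonyl)-2-(prop-1-en-2-yl)hept-6-enoyl]-1,3-oxazolidin-2-one, via dibutylboron dienolate 8 (not isolated)
Conditions: Bu2BOTf, Et3N, CH2Cl2, −78 → 0 °C; then 7, −78 → 0 °C; pH 7 buffer, MeOH, H2O2, 0 °C
Reagents that add atoms: none
Why: Evans syn-aldol reaction of a dienolate: γ-deprotonation gives the (Z)-boron dienolate 8, which adds through its α-carbon in a chair (Zimmerman–Traxler) transition state on the face opposite the benzyl group of the auxiliary, setting the CH(isopropenyl) centre (2S) and the carbinol centre (3R) together.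

Step 4
Reactants: 9 the aldol adduct
Product: 10 (2R,3R,6E)-7-(phenylsulfonyl)-2-(prop-1-en-2-yl)hept-6-ene-1,3-diol
Conditions: LiBH4, MeOH (1 equiv), Et2O, 0 °C
Reagents that add atoms: none
Why: Reductive cleavage of the N-acyl oxazolidinone with LiBH4 (hydride attack at the exocyclic carbonyl) gives the primary alcohol and returns the auxiliary, and should leave both stereocentres and the vinyl sulfone untouched at 0 °C.

Step 5
Reactants: 10 the syn-1,3-diol
Product: 11 (4R,5R)-2,2-dimethyl-4-[(3E)-4-(phenylsulfonyl)but-3-en-1-yl]-5-(prop-1-en-2-yl)-1,3-dioxane (4,5-cis)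
Conditions: 2,2-dimethoxypropane, PPTS (cat.), CH2Cl2, rt
Reagents that add atoms: 2,2-dimethoxypropane, COC(C)(C)OC
Why: Acid-catalysed transacetalization gives the six-membered acetonide, a temporary ring in which the syn-diol becomes a cis-4,5-disubstituted dioxane with the sulfonylbutenyl chain equatorial and the isopropenyl group axial.

Step 6
Reactants: 11 the acetonide
Product: 12 (4aR,6S,8aR)-2,2,5,5-tetramethyl-6-[(phenylsulfonyl)methyl]hexahydro-4H-1,3-benzodioxine (cis ring fusion; CH2SO2Ph cis to the CH2O arm at C4a)
Conditions: Fe(acac)3 (30 mol%), PhSiH3 (2.5 equiv), EtOH/HOCH2CH2OH, 60 °C, degassed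
Reagents that add atoms: none
Why: The iron hydride formed from Fe(acac)3 and PhSiH3 transfers a hydrogen atom to the CH2 terminus of the isopropenyl group, the only electron-rich alkene in 11, and the resulting tertiary radical adds to the β-carbon of the vinyl sulfone to forge the CH–C(CH3)2 bond, after which the α-sulfonyl radical is reduced and protonated by ethanol. The closest known reaction type is the iron-mediated reductive coupling of an unactivated alkene with an electron-poor alkene (hydrogen-atom-transfer-initiated Giese addition), run here intramolecularly. The cyclohexane closes in the 6-exo-trig mode through a chair that is cis-fused to the dioxane. The new stereocentre (the carbon bearing CH2SO2Ph) is controlled by the existing CH stereocentre of the dioxane: the acetonide holds the chain equatorial and the radical-bearing substituent axial on the dioxane, so the CH2O arm is equatorial on the forming ring and the vinyl sulfone takes the pseudo-equatorial position, which places CH2SO2Ph cis to the CH2O arm. The step needs chemoselective hydrogen-atom transfer and exo rather than endo closure; both are secured by the polarity match of a nucleophilic tertiary radical with the sulfone-activated alkene terminus and by keeping the future methylidene carbon at the carbinol level inside the acetonide, so that no second 1,1-disubstituted alkene and no β-carbonyl group (1,2-acyl shift) is present.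

Step 7
Reactants: 12 the cyclized sulfone
Product: 13 (4aR,6S,8aR)-2,2,5,5,6-pentamethylhexahydro-4H-1,3-benzodioxine
Conditions: 6% Na(Hg), Na2HPO4, MeOH/THF, −20 → 0 °C
Reagents that add atoms: none
Why: Reductive desulfonylation (electron transfer to the aryl sulfone, C–S cleavage, protonation by methanol) turns the activating CH2SO2Ph group into the methyl group and leaves the acetonide and all stereocentres untouched.

Step 8
Reactants: 13 the acetonide
Product: 14 (1R,2R,4S)-2-(hydroxymethyl)-3,3,4-trimethylcyclohexan-1-ol
Conditions: AcOH/H2O/THF, 40 °C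
Reagents that add atoms: none
Why: Mild acid hydrolysis of the acetonide removes the temporary ring and frees the 1,3-diol without affecting the stereocentres.

Step 9
Reactants: 14 the diol
Product: 15 (1S,3S,6R)-6-hydroxy-2,2,3-trimethylcyclohexane-1-carbaldehyde
Conditions: TEMPO (10 mol%), PhI(OAc)2, CH2Cl2, rt
Reagents that add atoms: none
Why: Oxoammonium-mediated oxidation (TEMPO with PhI(OAc)2) is selective for the primary over the hindered secondary alcohol and is not basic, so the α-stereocentre of the aldehyde is kept.

Step 10
Reactants: 15 the hydroxy aldehyde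
Product: 16 (1R,2S,4S)-2-[(E)-2-iodoethenyl]-3,3,4-trimethylcyclohexan-1-ol
Conditions: CrCl2, CHI3, THF/1,4-dioxane, 0 °C → rt
Reagents that add atoms: iodoform, IC(I)I
Why: Takai olefination with the gem-dichromium reagent from CHI3 and CrCl2 gives the (E)-vinyl iodide under neutral conditions that tolerate the free hydroxyl group and do not epimerize the α-centre.

Step 11
Reactants: 16 the iodo alcohol
Product: 17 (2S,4S)-2-[(E)-2-iodoethenyl]-3,3,4-trimethylcyclohexan-1-one
Conditions: Dess–Martin periodinane, NaHCO3, CH2Cl2, 0 °C → rt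
Reagents that add atoms: none
Why: Dess–Martin oxidation under buffered conditions converts the secondary alcohol into the ketone without enolizing the adjacent CH centre, whose substituent is already equatorial and cis to the ring methyl group.

Step 12
Reactants: 17 the ketone
Product: 18 (2R,6S)-2-[(E)-2-iodoethenyl]-1,1,6-trimethyl-3-methylidenecyclohexane
Conditions: Zn, CH2Br2, TiCl4, THF/CH2Cl2, 0 °C → rt
Reagents that add atoms: dibromomethane, BrCBr
Why: Lombardo methylenation with the zinc–titanium gem-dimetallic reagent from CH2Br2 converts the hindered, enolizable ketone into the exocyclic methylidene group without base, so the α-stereocentre is kept and the alkene stays out of conjugation.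

**Ring B**

Step 13
Reactants: 19 (7aS)-7a-methyl-2,3,7,7a-tetrahydro-1H-indene-1,5(6H)-dione ((S)-Hajos–Parrish ketone)
Product: 20 (8aS)-8a-methyl-4,7,8,8a-tetrahydro-2H-chromene-2,6(3H)-dione
Conditions: mCPBA, NaHCO3, CH2Cl2, 0 °C → rt
Reagents that add atoms: 3-chloroperoxybenzoic acid, OOC(=O)c1cccc(Cl)c1
Why: Baeyer–Villiger oxidation takes place at the saturated cyclopentanone rather than at the conjugated ketone, and the quaternary carbon migrates with retention, which places the oxygen of the future tertiary alcohol on the methyl-bearing stereocentre.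

Step 14
Reactants: 20 the enone lactone
Product: 21 3-[(6S)-6-hydroxy-6-methyl-3-oxocyclohex-1-en-1-yl]-N-methoxy-N-methylpropanamide
Conditions: MeNH(OMe)·HCl, AlMe3, CH2Cl2, 0 °C → rt
Reagents that add atoms: N,O-dimethylhydroxylamine hydrochloride, CNOC.Cl
Why: Aminolysis of the lactone with the aluminium amide (Weinreb amide formation) frees the tertiary alcohol and stores the chain end as an amide that can later be reduced selectively to the aldehyde.

Step 15
Reactants: 21 the hydroxy enone
Product: 22 3-[(6S)-6-{[(bromomethyl)dimethylsilyl]oxy}-6-methyl-3-oxocyclohex-1-en-1-yl]-N-methoxy-N-methylpropanamide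
Conditions: BrCH2SiMe2Cl, imidazole, DMF, 0 °C → rt
Reagents that add atoms: (bromomethyl)chlorodimethylsilane, C[Si](C)(Cl)CBr
Why: Silylation of the tertiary alcohol with the unhindered chlorosilane installs the bromomethylsilyl tether for the radical cyclization and touches no stereocentre.

Step 16
Reactants: 22 the bromomethylsilyl ether
Product: 23 N-methoxy-N-methyl-3-[(3aR,4S,7aS)-2,2,7a-trimethyl-5-oxo-4-(prop-2-en-1-yl)octahydro-2,1-benzoxasilol-3a-yl]propanamide (cis-fused oxasilolane; allyl cis to the CH2Si bridge)
Conditions: Bu3SnCH2CH=CH2 (3 equiv), AIBN (cat.), benzene, 80 °C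
Reagents that add atoms: allyltributylstannane, C=CC[Sn](CCCC)(CCCC)CCCC
Why: Silicon-tethered radical cyclization followed by Keck allylation: the silylmethyl radical closes 5-exo-trig onto the β-carbon of the enone, which forces the new CH2 group cis to the tether oxygen at the quaternary centre, and the resulting α-keto radical is allylated by SH2′ substitution on the stannane through axial attack on the face of the siloxane oxygen, anti to the 1,3-related angular methyl group.

Step 17
Reactants: 23 the allyl ketone
Product: 25 N-methoxy-N-methyl-3-[(3aR,4S,7aS)-4-(3-hydroxypropyl)-2,2,7a-trimethyl-5-oxooctahydro-2,1-benzoxasilol-3a-yl]propanamide, via B-alkyl-9-borabicyclononane 24 (not isolated)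
Conditions: 9-BBN (1.2 equiv), THF, 0 °C → rt; then NaBO3·4H2O, H2O, rt
Reagents that add atoms: sodium perborate, [Na+].[Na+].O[B-]1(O)OO[B-](O)(O)OO1
Why: Hydroboration with 9-BBN is anti-Markovnikov and much faster at the monosubstituted alkene than reduction of the hindered ketone or the amide, and perborate oxidizes the C–B bond of 24 to the primary alcohol while leaving the C–Si bond intact.

Step 18
Reactants: 25 the primary alcohol
Product: 26 3-[(3aR,4S,7aS)-3a-{3-[methoxy(methyl)amino]-3-oxopropyl}-2,2,7a-trimethyl-5-oxooctahydro-2,1-benzoxasilol-4-yl]propyl 2-(diethoxyphosphoryl)propanoate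
Conditions: 2-(diethoxyphosphoryl)propanoic acid, EDC·HCl, DMAP (cat.), CH2Cl2, 0 °C → rt
Reagents that add atoms: 2-(diethoxyphosphoryl)propanoic acid, CCOP(=O)(OCC)C(C)C(=O)O
Why: Steglich-type carbodiimide esterification of the only free hydroxyl group attaches the phosphonate needed for the ring-forming olefination.

Step 19
Reactants: 26 the keto phosphonate
Product: 27 tricyclic Weinreb amide: eight-membered (Z)-α-methyl-α,β-unsaturated lactone fused to the oxasilolane-fused cyclohexane (lactone C=O cis to the ring CH)
Conditions: NaH, THF, high dilution (2 mM), 0 → 60 °C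
Reagents that add atoms: none
Why: Intramolecular Horner–Wadsworth–Emmons olefination closes a temporary eight-membered unsaturated lactone, and because the ester carbonyl and the chain-bearing CH carbon lie in the same eight-membered ring the tetrasubstituted alkene can only form with the carbonyl cis to that carbon, which is the geometry of the enal in the target.

Step 20
Reactants: 27 the lactone Weinreb amide
Product: 28 the corresponding aldehyde (CHO in place of C(=O)N(OMe)Me)
Conditions: Cp2Zr(H)Cl (1.5 equiv), THF, rt
Reagents that add atoms: none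
Why: Cp2Zr(H)Cl reduces the tertiary (Weinreb) amide chemoselectively to the aldehyde and leaves the unsaturated lactone and the siloxane untouched.

Step 21
Reactants: 28 the aldehyde
Product: 29 (Z)-alkenyl pinacol boronate, CH=C(CH3)Bpin with boron trans to the chain
Conditions: CH3CH(Bpin)2, lithium 2,2,6,6-tetramethylpiperidide, THF, 0 °C; then 28, −78 °C → rt
Reagents that add atoms: 1,1-bis(pinacolboryl)ethane, CC(B1OC(C)(C)C(C)(C)O1)B1OC(C)(C)C(C)(C)O1
Why: Boron–Wittig olefination: the α-boryl carbanion adds to the aldehyde and syn B–O elimination through the less crowded arrangement (chain eclipsing methyl and not the remaining boryl group) gives the trisubstituted alkenyl boronate with boron trans to the chain.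

**Union and unmasking**

Step 22
Reactants: 18 the ring-A vinyl iodide; 29 the ring-B alkenyl boronate
Product: 30 coupled (E,E)-diene carrying the lactone and the siloxane
Conditions: PdCl2(dppf) (5 mol%), K3PO4 (aq.), THF, 45 °C, degassed
Reagents that add atoms: none
Why: Suzuki–Miyaura coupling at zerovalent palladium joins the alkenyl iodide and the alkenyl boronate with retention at both alkenes and therefore gives the (E,E)-diene.

Step 23
Reactants: 30 the coupled lactone
Product: 31 siloxane diol (allylic alcohol and hydroxypropyl alcohol freed from the lactone)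
Conditions: i-Bu2AlH (4 equiv), CH2Cl2, −78 → 0 °C; potassium sodium tartrate (aq.)
Reagents that add atoms: none
Why: i-Bu2AlH reduces the unsaturated lactone by 1,2-addition to the allylic alcohol and the primary alcohol of the hydroxypropyl chain without moving or isomerizing the tetrasubstituted alkene.

Step 24
Reactants: 31 the siloxane diol
Product: 32 tetraol (the target with CH2OH in place of CHO)
Conditions: KF, KHCO3, H2O2 (30%), THF/MeOH, rt → 40 °C
Reagents that add atoms: hydrogen peroxide, OO
Why: Tamao–Fleming oxidation (fluoride-assisted peroxide oxidation of the C–Si bond with retention and cleavage of the Si–O bond) removes the tether and leaves CH2OH cis to the tertiary hydroxyl group.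

Step 25
Reactants: 32 the tetraol
Product: 33 the target, CNP0149035.1
Conditions: MnO2 (activated, excess), CH2Cl2, rt
Reagents that add atoms: none
Why: Activated MnO2 oxidizes only the allylic primary alcohol, leaving the two saturated primary alcohols and the tertiary alcohol, and gives the Z-enal of the target.

**Compound list**

1 | (4S)-4-benzyl-1,3-oxazolidin-2-one | O=C1OC[C@H](Cc2ccccc2)N1 | starting material
2 | 3-methylbut-2-enoyl chloride | CC(C)=CC(Cl)=O | starting material
3 | N-lithio derivative of 1 | O=C1OC[C@H](Cc2ccccc2)N1[Li] | intermediate (not isolated)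
4 | (4S)-4-benzyl-3-(3-methylbut-2-enoyl)-1,3-oxazolidin-2-one | CC(C)=CC(=O)N1[C@@H](Cc2ccccc2)COC1=O | intermediate
5 | pent-4-enal | C=CCCC=O | starting material
6 | phenyl vinyl sulfone | C=CS(=O)(=O)c1ccccc1 | starting material
7 | (4E)-5-(phenylsulfonyl)pent-4-enal | O=CCC/C=C/S(=O)(=O)c1ccccc1 | intermediate
8 | dibutylboron (Z)-dienolate of 4 | CCCCB(CCCC)O/C(=C\C(C)=C)N1[C@@H](Cc2ccccc2)COC1=O | intermediate (not isolated)
9 | (4S)-4-benzyl-3-[(2S,3R,6E)-3-hydroxy-7-(phenylsulfonyl)-2-(prop-1-en-2-yl)hept-6-enoyl]-1,3-oxazolidin-2-one | CC(=C)[C@H](C(=O)N1[C@@H](Cc2ccccc2)COC1=O)[C@H](O)CC/C=C/S(=O)(=O)c1ccccc1 | intermediate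
10 | (2R,3R,6E)-7-(phenylsulfonyl)-2-(prop-1-en-2-yl)hept-6-ene-1,3-diol | CC(=C)[C@H](CO)[C@H](O)CC/C=C/S(=O)(=O)c1ccccc1 | intermediate
11 | (4R,5R)-2,2-dimethyl-4-[(3E)-4-(phenylsulfonyl)but-3-en-1-yl]-5-(prop-1-en-2-yl)-1,3-dioxane | CC(=C)[C@@H]1COC(C)(C)O[C@@H]1CC/C=C/S(=O)(=O)c1ccccc1 | intermediate
12 | (4aR,6S,8aR)-2,2,5,5-tetramethyl-6-[(phenylsulfonyl)methyl]hexahydro-4H-1,3-benzodioxine | CC1(C)[C@@H](CS(=O)(=O)c2ccccc2)CC[C@H]2OC(C)(C)OC[C@@H]12 | intermediate
13 | (4aR,6S,8aR)-2,2,5,5,6-pentamethylhexahydro-4H-1,3-benzodioxine | CC1(C)[C@@H](C)CC[C@H]2OC(C)(C)OC[C@@H]12 | intermediate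
14 | (1R,2R,4S)-2-(hydroxymethyl)-3,3,4-trimethylcyclohexan-1-ol | CC1(C)[C@@H](C)CC[C@@H](O)[C@H]1CO | intermediate
15 | (1S,3S,6R)-6-hydroxy-2,2,3-trimethylcyclohexane-1-carbaldehyde | CC1(C)[C@@H](C)CC[C@@H](O)[C@H]1C=O | intermediate
16 | (1R,2S,4S)-2-[(E)-2-iodoethenyl]-3,3,4-trimethylcyclohexan-1-ol | CC1(C)[C@@H](C)CC[C@@H](O)[C@H]1/C=C/I | intermediate
17 | (2S,4S)-2-[(E)-2-iodoethenyl]-3,3,4-trimethylcyclohexan-1-one | CC1(C)[C@@H](C)CCC(=O)[C@H]1/C=C/I | intermediate
18 | (2R,6S)-2-[(E)-2-iodoethenyl]-1,1,6-trimethyl-3-methylidenecyclohexane | CC1(C)[C@@H](C)CCC(=C)[C@H]1/C=C/I | intermediate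
19 | (7aS)-7a-methyl-2,3,7,7a-tetrahydro-1H-indene-1,5(6H)-dione | C[C@]12CCC(=O)C=C1CCC2=O | starting material
20 | (8aS)-8a-methyl-4,7,8,8a-tetrahydro-2H-chromene-2,6(3H)-dione | C[C@]12CCC(=O)C=C1CCC(=O)O2 | intermediate
21 | 3-[(6S)-6-hydroxy-6-methyl-3-oxocyclohex-1-en-1-yl]-N-methoxy-N-methylpropanamide | C[C@]1(O)CCC(=O)C=C1CCC(=O)N(C)OC | intermediate
22 | 3-[(6S)-6-{[(bromomethyl)dimethylsilyl]oxy}-6-methyl-3-oxocyclohex-1-en-1-yl]-N-methoxy-N-methylpropanamide | C[C@]1(O[Si](C)(C)CBr)CCC(=O)C=C1CCC(=O)N(C)OC | intermediate
23 | N-methoxy-N-methyl-3-[(3aR,4S,7aS)-2,2,7a-trimethyl-5-oxo-4-(prop-2-en-1-yl)octahydro-2,1-benzoxasilol-3a-yl]propanamide | CON(C)C(=O)CC[C@@]1(C[Si](C)(C)O2)[C@H](CC=C)C(=O)CC[C@@]12C | intermediate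
24 | B-alkyl-9-borabicyclo[3.3.1]nonane adduct of 23 | CON(C)C(=O)CC[C@@]1(C[Si](C)(C)O2)[C@H](CCCB3C4CCCC3CCC4)C(=O)CC[C@@]12C | intermediate (not isolated)
25 | N-methoxy-N-methyl-3-[(3aR,4S,7aS)-4-(3-hydroxypropyl)-2,2,7a-trimethyl-5-oxooctahydro-2,1-benzoxasilol-3a-yl]propanamide | CON(C)C(=O)CC[C@@]1(C[Si](C)(C)O2)[C@H](CCCO)C(=O)CC[C@@]12C | intermediate
26 | 2-(diethoxyphosphoryl)propanoate ester of 25 | CON(C)C(=O)CC[C@@]1(C[Si](C)(C)O2)[C@H](CCCOC(=O)C(C)P(=O)(OCC)OCC)C(=O)CC[C@@]12C | intermediate
27 | tricyclic Weinreb amide with the eight-membered (Z)-unsaturated lactone | CON(C)C(=O)CC[C@@]1(C[Si](C)(C)O2)[C@@H]3CCCOC(=O)/C(C)=C3/CC[C@@]12C | intermediate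
28 | aldehyde corresponding to 27 | O=CCC[C@@]1(C[Si](C)(C)O2)[C@@H]3CCCOC(=O)/C(C)=C3/CC[C@@]12C | intermediate
29 | (Z)-alkenyl pinacol boronate from 28 | CC1(C)OB(OC1(C)C)/C(C)=C/CC[C@@]2(C[Si](C)(C)O3)[C@@H]4CCCOC(=O)/C(C)=C4/CC[C@@]23C | intermediate
30 | coupled (E,E)-diene with lactone and siloxane | C=C1CC[C@H](C)C(C)(C)[C@@H]1/C=C/C(C)=C/CC[C@@]2(C[Si](C)(C)O3)[C@@H]4CCCOC(=O)/C(C)=C4/CC[C@@]23C | intermediate
31 | siloxane diol | C=C1CC[C@H](C)C(C)(C)[C@@H]1/C=C/C(C)=C/CC[C@@]2(C[Si](C)(C)O3)[C@H](CCCO)/C(=C(/C)CO)CC[C@@]23C | intermediate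
32 | tetraol (allylic alcohol of the target) | C=C1CC[C@H](C)C(C)(C)[C@@H]1/C=C/C(C)=C/CC[C@@]1(CO)[C@H](CCCO)/C(=C(/C)CO)CC[C@]1(C)O | intermediate
33 | CNP0149035.1 | C=C1CC[C@H](C)C(C)(C)[C@@H]1/C=C/C(C)=C/CC[C@@]1(CO)[C@H](CCCO)/C(=C(/C)C=O)CC[C@]1(C)O | target

**Count and risks**

Total step count: 25. Longest linear sequence: 15 steps (steps 2–12, then 22–25).

Steps most likely to fail:

1. Step 19 (intramolecular Horner–Wadsworth–Emmons). What may go wrong: the eight-membered ring does not close, because intermolecular olefination to oligomers and base-induced epimerization at the ketone α-carbon outrun the intramolecular reaction. Fallback, from 25 back to 27: acylation of 25 with 2-bromopropanoyl bromide and pyridine should give the 2-bromopropanoate F1. SmI2 in THF at high dilution should turn the bromo ester into its samarium enolate, which adds to the ring ketone (intramolecular Reformatsky reaction, a ring closure used for medium-ring lactones) to give the β-hydroxy lactone F2. Dehydration of the tertiary alcohol of F2 with SOCl2/pyridine (or the Burgess reagent) inside the eight-membered ring can only deliver the Z-alkene and gives 27.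

2. Step 16 (radical cyclization with allyl transfer). What may go wrong: poor facial selectivity in the allyl transfer (the stannane meets the α-keto radical on the face of the angular methyl group and gives the epimer at the CH–allyl carbon), or allylation of the silylmethyl radical before it cyclizes. Fallback, from 21 back to 23: the order of bond formation at that carbon is reversed, so that hydrogen and not allyl arrives last. Iodination of 21 (I2, pyridine, CH2Cl2) should give the α-iodo enone F3. Stille coupling with Bu3SnCH2CH=CH2 (Pd2(dba)3, AsPh3) should give the 2-allyl enone F4. Silylation with BrCH2SiMe2Cl/imidazole should give the tether-bearing enone F5. Bu3SnH/AIBN would then close the oxasilolane as before, and the tertiary α-keto radical would take its hydrogen atom from Bu3SnH on the face that the stannane preferred, which gives 23.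

3. Step 6 (key ring closure). What may go wrong: the hydride system reduces the tertiary radical (net hydrogenation of the isopropenyl group) or the vinyl sulfone before the six-membered ring closes. Fallback, from 11 back to 12: epoxidation of the isopropenyl group of 11 (mCPBA, NaHCO3; the sulfonyl alkene is inert) should give the epoxide F6. Cp2TiCl, made from Cp2TiCl2 and Zn (trivalent titanium), opens the epoxide reductively to the same kind of tertiary radical without any hydride donor. The 6-exo addition to the vinyl sulfone, reduction of the α-sulfonyl radical and protonation should give the primary alcohol F7, in which one of the geminal methyl groups carries OH. Appel iodination (I2, PPh3, imidazole) to the neopentyl iodide F8 and reduction with Bu3SnH/AIBN would return 12.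

**Further compounds**

F1 | step 19 | 2-bromopropanoate ester of 25 | CON(C)C(=O)CC[C@@]1(C[Si](C)(C)O2)[C@H](CCCOC(=O)C(C)Br)C(=O)CC[C@@]12C
F2 | step 19 | eight-membered β-hydroxy lactone (tertiary alcohol, mixture of isomers at the two new centres) | CON(C)C(=O)CC[C@@]1(C[Si](C)(C)O2)[C@@H]3CCCOC(=O)C(C)C3(O)CC[C@@]12C
F3 | step 16 | 3-[(6S)-6-hydroxy-2-iodo-6-methyl-3-oxocyclohex-1-en-1-yl]-N-methoxy-N-methylpropanamide | C[C@]1(O)CCC(=O)C(I)=C1CCC(=O)N(C)OC
F4 | step 16 | 3-[(6S)-6-hydroxy-6-methyl-3-oxo-2-(prop-2-en-1-yl)cyclohex-1-en-1-yl]-N-methoxy-N-methylpropanamide | C[C@]1(O)CCC(=O)C(CC=C)=C1CCC(=O)N(C)OC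
F5 | step 16 | (bromomethyl)dimethylsilyl ether of F4 | C[C@]1(O[Si](C)(C)CBr)CCC(=O)C(CC=C)=C1CCC(=O)N(C)OC
F6 | step 6 | epoxide of the isopropenyl group of 11 (mixture at the epoxide carbon) | CC1(CO1)[C@@H]2COC(C)(C)O[C@@H]2CC/C=C/S(=O)(=O)c3ccccc3
F7 | step 6 | cyclized sulfone with one geminal CH2OH in place of CH3 | CC1(CO)[C@@H](CS(=O)(=O)c2ccccc2)CC[C@H]2OC(C)(C)OC[C@@H]12
F8 | step 6 | neopentyl iodide from F7 | CC1(CI)[C@@H](CS(=O)(=O)c2ccccc2)CC[C@H]2OC(C)(C)OC[C@@H]12
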